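**Plan**

- Retrosynthesis: the two C–C bonds of the methylene bridge are cut first (pyrone C3–CH2 and CH2–arene), leaving 6-ethyl-4-hydroxy-5-methyl-2-pyrone, a one-carbon iminium unit and the prenylated acylphloroglucinol.
- The benzene ring is then cut at two bonds, C(OH)–C(side chain) and C(prenyl)–C(O) on the far side, into a siloxyalkyne and a 3-siloxycyclobutenone.
- Enabling feature: in the benzene ring the three oxygen-bearing carbons alternate with the three carbon-substituted ones, so each C–O carbon can begin as a ketene carbonyl, an ynol carbon or an enol carbon, and the acyl and prenyl positions arrive as substituents of the alkyne and of the four-membered ring.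
- Forward order of rings: the four-membered ring (alkylketene plus ethoxyethyne), then the benzene ring by benzannulation, the pyrone ring separately from pentan-3-one and malonyl dichloride; the two halves are joined last through CH2.
- Stereochemistry: the single stereocentre is C3 of L-isoleucine; it sits next to a silyl-protected carbinol (the former C2, sacrificial) and is never alpha to a carbonyl until the ketone is unveiled in step 13.

Key step: step 10

Remark: 5-methylhex-4-enoic acid, ethoxyethyne and malonyl dichloride are taken as catalogue chemicals; because the three ring oxygens end on alternate carbons, a positional isomer of the siloxycyclobutenone with prenyl at C4 would converge on the same tris(triisopropylsilyl) ether after the benzannulation and the phenol silylation, so its presence would not be harmful.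

**Route**

Step 1
Reactants: 1 L-isoleucine
Product: 2 (2S,3S)-2-hydroxy-3-methylpentanoic acid
Conditions: NaNO2, 1 M H2SO4 (aq), 0 °C → rt
Reagents that add atoms: water, O
Why: Diazotisation of the alpha-amino acid replaces nitrogen by hydroxyl with net retention (double inversion through carboxylate participation), and the methyl-bearing centre is not touched.

Step 2
Reactants: 2 (2S,3S)-2-hydroxy-3-methylpentanoic acid
Product: 3 methyl (2S,3S)-2-hydroxy-3-methylpentanoate
Conditions: MeOH, H2SO4 (cat.), reflux
Reagents that add atoms: methanol, CO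
Why: Fischer esterification, which leaves both stereocentres alone.

Step 3
Reactants: 3 methyl (2S,3S)-2-hydroxy-3-methylpentanoate
Product: 4 methyl (2S,3S)-3-methyl-2-(triethylsilyloxy)pentanoate
Conditions: Et3SiCl, imidazole, DMF, 0 °C → rt
Reagents that add atoms: chlorotriethylsilane, CC[Si](Cl)(CC)CC
Why: Imidazole-mediated silylation of a secondary alcohol; the triethylsilyl group is chosen because an alkyl triethylsilyl ether can later be cleaved beside aryl triisopropylsilyl ethers.

Step 4
Reactants: 4 methyl (2S,3S)-3-methyl-2-(triethylsilyloxy)pentanoate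
Product: 6 (3S,4S)-4-methyl-3-(triethylsilyloxy)hex-1-yne, via aldehyde 5 (not isolated)
Conditions: i-Bu2AlH, CH2Cl2, −78 °C; then MeOH, K2CO3, dimethyl (1-diazo-2-oxopropyl)phosphonate, −78 °C → rt
Reagents that add atoms: dimethyl (1-diazo-2-oxopropyl)phosphonate, CC(=O)C(=[N+]=[N-])P(=O)(OC)OC
Why: Partial reduction of the alpha-silyloxy ester should stop at the aluminium hemiacetal at −78 °C, and the aldehyde released by methanol undergoes Seyferth–Gilbert homologation with the Ohira–Bestmann reagent in the same flask; the methyl-bearing centre cannot enolise and any erosion at the carbinol carbon is harmless because that centre is later oxidised.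

Step 5
Reactants: 6 (3S,4S)-4-methyl-3-(triethylsilyloxy)hex-1-yne
Product: 9 (3S,4S)-4-methyl-3-(triethylsilyloxy)-1-(triisopropylsilyloxy)hex-1-yne, via lithium acetylide 7 (not isolated), via lithium ynolate 8 (not isolated)
Conditions: LiN(SiMe3)2, THF, −78 °C; t-BuOOLi (from t-BuOOH and LiN(SiMe3)2), −78 → 0 °C; i-Pr3SiOTf, −78 → 0 °C
Reagents that add atoms: tert-butyl hydroperoxide, CC(C)(C)OO; triisopropylsilyl trifluoromethanesulfonate, CC(C)[Si](OS(=O)(=O)C(F)(F)F)(C(C)C)C(C)C
Why: Electrophilic oxygenation of a lithium acetylide by lithium tert-butyl peroxide gives the ynolate, and the bulky silyl triflate traps it on oxygen as a thermally robust siloxyalkyne, an established route to such ynol ethers from terminal alkynes.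

Step 6
Reactants: 10 5-methylhex-4-enoic acid
Product: 11 5-methylhex-4-enoyl chloride
Conditions: (COCl)2, DMF (cat.), CH2Cl2, 0 °C → rt
Reagents that add atoms: oxalyl chloride, O=C(Cl)C(=O)Cl
Why: Acid chloride formation under Vilsmeier-type catalysis at low temperature, mild enough for the trisubstituted alkene.

Step 7
Reactants: 11 5-methylhex-4-enoyl chloride; 12 ethoxyethyne
Product: 15 3-ethoxy-2-(3-methylbut-2-enyl)cyclobut-2-en-1-one, via prenylketene 13 (not isolated), via 4-prenyl isomer 14 (not isolated)
Conditions: Et3N, Et2O, 0 °C → rt, slow addition of 11 to excess 12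
Reagents that add atoms: none
Why: Dehydrochlorination gives the monoalkylketene, which undergoes the known ketene–ynol ether [2+2] cycloaddition (nucleophilic alkyne CH onto the ketene carbonyl carbon), and the first-formed 4-substituted adduct is expected to move its double bond into the conjugated tetrasubstituted position under the amine; both double-bond isomers hydrolyse to the same dione in step 8, so the position of this equilibrium is of no consequence.

Step 8
Reactants: 15 3-ethoxy-2-(3-methylbut-2-enyl)cyclobut-2-en-1-one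
Product: 16 3-hydroxy-2-(3-methylbut-2-enyl)cyclobut-2-en-1-one
Conditions: 1 M HCl (aq), THF, 0 °C → rt
Reagents that add atoms: water, O
Why: Acid hydrolysis of the vinylogous ester to the enolised cyclobutane-1,3-dione, a known reaction of 3-ethoxycyclobutenones that is run cold and briefly to spare the prenyl alkene.

Step 9
Reactants: 16 3-hydroxy-2-(3-methylbut-2-enyl)cyclobut-2-en-1-one
Product: 17 2-(3-methylbut-2-enyl)-3-(triisopropylsilyloxy)cyclobut-2-en-1-one
Conditions: i-Pr3SiCl, Et3N, CH2Cl2, 0 °C; used without chromatography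
Reagents that add atoms: chlorotriisopropylsilane, CC(C)[Si](Cl)(C(C)C)C(C)C
Why: O-silylation of a vinylogous acid proceeds like that of a carboxylic acid, the delocalised enolate across C1–C2–C3 has two equivalent oxygens, and the bulky silyl group should make the vinylogous silyl ester tolerably stable to moisture.

Step 10
Reactants: 17 2-(3-methylbut-2-enyl)-3-(triisopropylsilyloxy)cyclobut-2-en-1-one; 9 (3S,4S)-4-methyl-3-(triethylsilyloxy)-1-(triisopropylsilyloxy)hex-1-yne
Product: 22 2-[(1S,2S)-2-methyl-1-(triethylsilyloxy)butyl]-4-(3-methylbut-2-enyl)-3,5-bis(triisopropylsilyloxy)phenol, via siloxyvinylketene 18 (not isolated), via vinylcyclobutenone adduct 19 (not isolated), via dienylketene 20 (not isolated), via cyclohexadienone 21 (not isolated)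
Conditions: PhMe, sealed tube, Ar, 80 → 120 °C, 9 in slight excess
Reagents that add atoms: none
Why: Proposed new method: on heating, 17 should open by 4π electrocyclic cleavage of its C1–C4 bond to siloxyvinylketene 18, the nucleophilic C2 of siloxyalkyne 9 (beta to oxygen) should add to the ketene carbonyl carbon in a [2+2] cycloaddition that makes the two new skeletal bonds, and adduct 19 should reopen (4π) to dienylketene 20. The benzene ring is then closed by thermal disrotatory 6π electrocyclisation of 20, ketene carbon onto the terminal CH2, giving dienone 21, which enolises to phenol 22; the four-membered ring of 19 is only a relay. The closest known reaction is the Danheiser benzannulation of 3-alkyl- and 3-arylcyclobutenones with triisopropylsiloxyalkynes to resorcinol monosilyl ethers, and the untested element is the 3-siloxy group of 17, a vinylogous silyl ester expected to open more slowly, which is why the temperature is raised stepwise. No stereocentre is created, since the quaternary carbon of 19 is lost on ring opening and the two side-chain centres carry no acidic hydrogen under neutral heat. The one selectivity required is the orientation of the [2+2] addition, fixed by the polarisation of the ynol ether against the electrophilic ketene carbon, and it places the side chain ortho to the new hydroxyl and the three oxygens on alternate carbons. A slight excess of 9 should intercept 18 before it dimerises or acylates 22.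

Step 11
Reactants: 22 2-[(1S,2S)-2-methyl-1-(triethylsilyloxy)butyl]-4-(3-methylbut-2-enyl)-3,5-bis(triisopropylsilyloxy)phenol
Product: 23 triethyl{(1S,2S)-2-methyl-1-[3-(3-methylbut-2-enyl)-2,4,6-tris(triisopropylsilyloxy)phenyl]butoxy}silane
Conditions: i-Pr3SiOTf, 2,6-lutidine, CH2Cl2, 0 °C → rt
Reagents that add atoms: triisopropylsilyl trifluoromethanesulfonate, CC(C)[Si](OS(=O)(=O)C(F)(F)F)(C(C)C)C(C)C
Why: Silyl triflate silylation of the one free phenol, which has a hydrogen as one ortho neighbour, removes the ortho-hydroxybenzyl motif that would otherwise invite quinone methide formation once the carbinol is freed.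

Step 12
Reactants: 23 triethyl{(1S,2S)-2-methyl-1-[3-(3-methylbut-2-enyl)-2,4,6-tris(triisopropylsilyloxy)phenyl]butoxy}silane
Product: 24 (1S,2S)-2-methyl-1-[3-(3-methylbut-2-enyl)-2,4,6-tris(triisopropylsilyloxy)phenyl]butan-1-ol
Conditions: HF·pyridine, pyridine, THF, 0 °C
Reagents that add atoms: none
Why: Under buffered acidic fluoride an alkyl triethylsilyl ether is cleaved well before bulky aryl triisopropylsilyl ethers, the usual order of lability for HF-based desilylation, and the pyridine buffer keeps the electron-rich benzylic C–O bond from ionising.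

Step 13
Reactants: 24 (1S,2S)-2-methyl-1-[3-(3-methylbut-2-enyl)-2,4,6-tris(triisopropylsilyloxy)phenyl]butan-1-ol
Product: 25 (2S)-2-methyl-1-[3-(3-methylbut-2-enyl)-2,4,6-tris(triisopropylsilyloxy)phenyl]butan-1-one
Conditions: Dess–Martin periodinane, NaHCO3, CH2Cl2, 0 °C → rt
Reagents that add atoms: none
Why: Dess–Martin oxidation of a hindered benzylic alcohol under buffered, near-neutral conditions tolerates the prenyl alkene and aryl silyl ethers and should not epimerise the new alpha-stereocentre of the twisted di-ortho-substituted aryl ketone.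

Step 14
Reactants: 25 (2S)-2-methyl-1-[3-(3-methylbut-2-enyl)-2,4,6-tris(triisopropylsilyloxy)phenyl]butan-1-one
Product: 26 (2S)-2-methyl-1-[2,4,6-trihydroxy-3-(3-methylbut-2-enyl)phenyl]butan-1-one
Conditions: Bu4NF, AcOH, THF, 0 °C, Ar
Reagents that add atoms: none
Why: Fluoride cleaves aryl silyl ethers readily, and acetic acid buffering protonates each phenoxide as it forms, which should prevent base-induced epimerisation and air oxidation of the electron-rich triol.

Step 15
Reactants: 27 pentan-3-one
Product: 28 (Z)-3-(trimethylsilyloxy)pent-2-ene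
Conditions: Me3SiOTf, Et3N, CH2Cl2, 0 °C
Reagents that add atoms: trimethylsilyl trifluoromethanesulfonate, C[Si](C)(C)OS(=O)(=O)C(F)(F)F
Why: Soft enolisation and O-silylation of a symmetrical ketone gives the silyl enol ether, mainly as the Z isomer, and its geometry has no bearing on the next step.

Step 16
Reactants: 28 (Z)-3-(trimethylsilyloxy)pent-2-ene; 29 malonyl dichloride
Product: 31 6-ethyl-4-hydroxy-5-methyl-2H-pyran-2-one, via triketo acid chloride 30 (not isolated)
Conditions: Et2O, −78 °C → rt
Reagents that add atoms: none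
Why: C-acylation of the silyl enol ether by one acyl chloride followed by closure of the enolised diketone oxygen onto the second acyl chloride is a known one-flask synthesis of 5,6-disubstituted 4-hydroxy-2-pyrones from ketone silyl enol ethers.

Step 17
Reactants: 31 6-ethyl-4-hydroxy-5-methyl-2H-pyran-2-one
Product: 32 3-[(dimethylamino)methyl]-6-ethyl-4-hydroxy-5-methyl-2H-pyran-2-one
Conditions: [Me2N=CH2]I (Eschenmoser's salt), Et3N, CH2Cl2, 0 °C → rt
Reagents that add atoms: N,N-dimethylmethyleneiminium iodide, C=[N+](C)C.[I-]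
Why: Mannich reaction at the nucleophilic C3 of the 4-hydroxy-2-pyrone with a preformed iminium salt, run cold so that the Mannich base is obtained before it can eliminate and capture a second pyrone.

Step 18
Reactants: 26 (2S)-2-methyl-1-[2,4,6-trihydroxy-3-(3-methylbut-2-enyl)phenyl]butan-1-one; 32 3-[(dimethylamino)methyl]-6-ethyl-4-hydroxy-5-methyl-2H-pyran-2-one
Product: 34 6-ethyl-4-hydroxy-5-methyl-3-{[2,4,6-trihydroxy-3-[(2S)-2-methylbutanoyl]-5-(3-methylbut-2-enyl)phenyl]methyl}-2H-pyran-2-one, via methylidenepyrandione 33 (not isolated)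
Conditions: MeCN (degassed), Ar, 60 °C
Reagents that add atoms: none
Why: Thermal loss of dimethylamine from the Mannich base gives a quinone-methide-like methylidene dione that is captured by the only unsubstituted ring carbon of the phloroglucinol (Friedel–Crafts-type Michael addition, then rearomatisation), the established way to methylene-bridged acylphloroglucinol–pyrone dimers, under conditions mild enough for the alpha-stereocentre.

**Compound list**

1 | L-isoleucine | CC[C@H](C)[C@H](N)C(=O)O | starting material
2 | (2S,3S)-2-hydroxy-3-methylpentanoic acid | CC[C@H](C)[C@H](O)C(=O)O | intermediate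
3 | methyl (2S,3S)-2-hydroxy-3-methylpentanoate | CC[C@H](C)[C@H](O)C(=O)OC | intermediate
4 | methyl (2S,3S)-3-methyl-2-(triethylsilyloxy)pentanoate | CC[C@H](C)[C@H](O[Si](CC)(CC)CC)C(=O)OC | intermediate
5 | (2S,3S)-3-methyl-2-(triethylsilyloxy)pentanal | CC[C@H](C)[C@H](O[Si](CC)(CC)CC)C=O | intermediate
6 | (3S,4S)-4-methyl-3-(triethylsilyloxy)hex-1-yne | CC[C@H](C)[C@H](O[Si](CC)(CC)CC)C#C | intermediate
7 | [(3S,4S)-4-methyl-3-(triethylsilyloxy)hex-1-yn-1-yl]lithium | CC[C@H](C)[C@H](O[Si](CC)(CC)CC)C#C[Li] | intermediate
8 | lithium (3S,4S)-4-methyl-3-(triethylsilyloxy)hex-1-yn-1-olate | CC[C@H](C)[C@H](O[Si](CC)(CC)CC)C#C[O-].[Li+] | intermediate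
9 | (3S,4S)-4-methyl-3-(triethylsilyloxy)-1-(triisopropylsilyloxy)hex-1-yne | CC[C@H](C)[C@H](O[Si](CC)(CC)CC)C#CO[Si](C(C)C)(C(C)C)C(C)C | intermediate
10 | 5-methylhex-4-enoic acid | CC(C)=CCCC(=O)O | starting material
11 | 5-methylhex-4-enoyl chloride | CC(C)=CCCC(=O)Cl | intermediate
12 | ethoxyethyne | CCOC#C | starting material
13 | 5-methylhexa-1,4-dien-1-one (prenylketene) | CC(C)=CCC=C=O | intermediate
14 | 3-ethoxy-4-(3-methylbut-2-enyl)cyclobut-2-en-1-one (racemic) | CCOC1=CC(=O)C1CC=C(C)C | intermediate
15 | 3-ethoxy-2-(3-methylbut-2-enyl)cyclobut-2-en-1-one | CCOC1=C(CC=C(C)C)C(=O)C1 | intermediate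
16 | 3-hydroxy-2-(3-methylbut-2-enyl)cyclobut-2-en-1-one | OC1=C(CC=C(C)C)C(=O)C1 | intermediate
17 | 2-(3-methylbut-2-enyl)-3-(triisopropylsilyloxy)cyclobut-2-en-1-one | O=C1CC(O[Si](C(C)C)(C(C)C)C(C)C)=C1CC=C(C)C | intermediate
18 | 2-(3-methylbut-2-enyl)-3-(triisopropylsilyloxy)buta-1,3-dien-1-one | O=C=C(CC=C(C)C)C(=C)O[Si](C(C)C)(C(C)C)C(C)C | intermediate
19 | 2-[(1S,2S)-2-methyl-1-(triethylsilyloxy)butyl]-4-(3-methylbut-2-enyl)-3-(triisopropylsilyloxy)-4-[1-(triisopropylsilyloxy)ethenyl]cyclobut-2-en-1-one (both epimers at C4) | O=C1C([C@@H](O[Si](CC)(CC)CC)[C@@H](C)CC)=C(O[Si](C(C)C)(C(C)C)C(C)C)C1(CC=C(C)C)C(=C)O[Si](C(C)C)(C(C)C)C(C)C | intermediate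
20 | 2-[(1S,2S)-2-methyl-1-(triethylsilyloxy)butyl]-4-(3-methylbut-2-enyl)-3,5-bis(triisopropylsilyloxy)hexa-1,3,5-trien-1-one (ketene and vinyl termini cis) | C=C(O[Si](C(C)C)(C(C)C)C(C)C)/C(CC=C(C)C)=C(O[Si](C(C)C)(C(C)C)C(C)C)\C(=C=O)[C@@H](O[Si](CC)(CC)CC)[C@@H](C)CC | intermediate
21 | 2-[(1S,2S)-2-methyl-1-(triethylsilyloxy)butyl]-4-(3-methylbut-2-enyl)-3,5-bis(triisopropylsilyloxy)cyclohexa-2,4-dien-1-one | O=C1CC(O[Si](C(C)C)(C(C)C)C(C)C)=C(CC=C(C)C)C(O[Si](C(C)C)(C(C)C)C(C)C)=C1[C@@H](O[Si](CC)(CC)CC)[C@@H](C)CC | intermediate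
22 | 2-[(1S,2S)-2-methyl-1-(triethylsilyloxy)butyl]-4-(3-methylbut-2-enyl)-3,5-bis(triisopropylsilyloxy)phenol | CC[C@H](C)[C@H](O[Si](CC)(CC)CC)c1c(O)cc(O[Si](C(C)C)(C(C)C)C(C)C)c(CC=C(C)C)c1O[Si](C(C)C)(C(C)C)C(C)C | intermediate
23 | triethyl{(1S,2S)-2-methyl-1-[3-(3-methylbut-2-enyl)-2,4,6-tris(triisopropylsilyloxy)phenyl]butoxy}silane | CC[C@H](C)[C@H](O[Si](CC)(CC)CC)c1c(O[Si](C(C)C)(C(C)C)C(C)C)cc(O[Si](C(C)C)(C(C)C)C(C)C)c(CC=C(C)C)c1O[Si](C(C)C)(C(C)C)C(C)C | intermediate
24 | (1S,2S)-2-methyl-1-[3-(3-methylbut-2-enyl)-2,4,6-tris(triisopropylsilyloxy)phenyl]butan-1-ol | CC[C@H](C)[C@H](O)c1c(O[Si](C(C)C)(C(C)C)C(C)C)cc(O[Si](C(C)C)(C(C)C)C(C)C)c(CC=C(C)C)c1O[Si](C(C)C)(C(C)C)C(C)C | intermediate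
25 | (2S)-2-methyl-1-[3-(3-methylbut-2-enyl)-2,4,6-tris(triisopropylsilyloxy)phenyl]butan-1-one | CC[C@H](C)C(=O)c1c(O[Si](C(C)C)(C(C)C)C(C)C)cc(O[Si](C(C)C)(C(C)C)C(C)C)c(CC=C(C)C)c1O[Si](C(C)C)(C(C)C)C(C)C | intermediate
26 | (2S)-2-methyl-1-[2,4,6-trihydroxy-3-(3-methylbut-2-enyl)phenyl]butan-1-one | CC[C@H](C)C(=O)c1c(O)cc(O)c(CC=C(C)C)c1O | intermediate
27 | pentan-3-one | CCC(=O)CC | starting material
28 | (Z)-3-(trimethylsilyloxy)pent-2-ene | C/C=C(/CC)O[Si](C)(C)C | intermediate
29 | malonyl dichloride | O=C(Cl)CC(=O)Cl | starting material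
30 | 4-methyl-3,5-dioxoheptanoyl chloride | CCC(=O)C(C)C(=O)CC(=O)Cl | intermediate
31 | 6-ethyl-4-hydroxy-5-methyl-2H-pyran-2-one | CCc1oc(=O)cc(O)c1C | intermediate
32 | 3-[(dimethylamino)methyl]-6-ethyl-4-hydroxy-5-methyl-2H-pyran-2-one | CCc1oc(=O)c(CN(C)C)c(O)c1C | intermediate
33 | 6-ethyl-5-methyl-3-methylidene-2H-pyran-2,4(3H)-dione | CCC1=C(C)C(=O)C(=C)C(=O)O1 | intermediate
34 | 6-ethyl-4-hydroxy-5-methyl-3-{[2,4,6-trihydroxy-3-[(2S)-2-methylbutanoyl]-5-(3-methylbut-2-enyl)phenyl]methyl}-2H-pyran-2-one | CCc1oc(=O)c(Cc2c(O)c(CC=C(C)C)c(O)c(C(=O)[C@@H](C)CC)c2O)c(O)c1C | target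

**Count and risks**

Total step count: 18. Longest linear sequence: 11 steps (steps 1–5, 10–14 and 18).

Step 10 (carries the label). The vinylogous silyl ester 17 may resist electrocyclic opening, so that at the temperature required the hindered alkyne 9 adds too slowly and ketene 18 is consumed by dimerisation, by acylation of the product phenol or by silyl transfer. The fallback uses known chemistry, sets out from hydroxy acid 2 and comes back to the route at triol 26. Oxidative decarboxylation of 2 with Pb(OAc)4 in CH2Cl2 at 0 °C should give (2S)-2-methylbutanal F1, to be used cold and at once. In parallel, phloroglucinol is protected with MOMCl and i-Pr2NEt as 1,3,5-tris(methoxymethoxy)benzene F2, and ortho-lithiation (n-BuLi, THF, 0 °C) followed by 1-bromo-3-methylbut-2-ene gives 2-(3-methylbut-2-enyl)-1,3,5-tris(methoxymethoxy)benzene F3. A second ortho-lithiation of F3 and addition to F1 at −78 °C gives (2S)-2-methyl-1-[3-(3-methylbut-2-enyl)-2,4,6-tris(methoxymethoxy)phenyl]butan-1-ol F4 as a mixture of carbinol epimers. Dess–Martin oxidation then gives (2S)-2-methyl-1-[3-(3-methylbut-2-enyl)-2,4,6-tris(methoxymethoxy)phenyl]butan-1-one F5, and HCl in MeOH at rt removes the three acetals to give 26.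

Step 12. Cleavage of the aryl silyl ethers may keep pace with that of the shielded alkyl triethylsilyl ether, or the electron-rich benzylic C–O bond may ionise and lose a proton from the neighbouring stereocentre. The fallback sets out from 23 and comes back at ketone 25: 23 is treated with 2-iodoxybenzoic acid in DMSO at rt, a reagent known to cleave triethylsilyl ethers beside bulkier silyl ethers and to oxidise the released alcohol in the same flask, so that the free carbinol is never handled; this fallback makes no new compound (F0).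

Step 5. Oxygen transfer to the hindered acetylide may be incomplete, the ynolate may expel silanolate from the neighbouring carbon, or silylation may occur on carbon to give a silylketene. The fallback sets out from ester 4 and comes back at 9 through the same ynolate 8, by the Kowalski ynolate route. LiCHBr2 (from CH2Br2 and lithium 2,2,6,6-tetramethylpiperidide, THF, −78 °C) adds to 4 to give (3S,4S)-1,1-dibromo-4-methyl-3-(triethylsilyloxy)hexan-2-one F6, held as its lithium enolate with LiN(SiMe3)2. Bromine–lithium exchange with n-BuLi and warming should trigger the carbenoid rearrangement to 8, which is trapped with i-Pr3SiOTf as 9. This variant would also shorten the route by one step.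

**Further compounds**

F1 | step 10 | (2S)-2-methylbutanal | CC[C@H](C)C=O
F2 | step 10 | 1,3,5-tris(methoxymethoxy)benzene | COCOc1cc(OCOC)cc(OCOC)c1
F3 | step 10 | 2-(3-methylbut-2-enyl)-1,3,5-tris(methoxymethoxy)benzene | COCOc1cc(OCOC)c(CC=C(C)C)c(OCOC)c1
F4 | step 10 | (2S)-2-methyl-1-[3-(3-methylbut-2-enyl)-2,4,6-tris(methoxymethoxy)phenyl]butan-1-ol (both carbinol epimers) | CC[C@H](C)C(O)c1c(OCOC)cc(OCOC)c(CC=C(C)C)c1OCOC
F5 | step 10 | (2S)-2-methyl-1-[3-(3-methylbut-2-enyl)-2,4,6-tris(methoxymethoxy)phenyl]butan-1-one | CC[C@H](C)C(=O)c1c(OCOC)cc(OCOC)c(CC=C(C)C)c1OCOC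
F0 | step 12 | none | none
F6 | step 5 | (3S,4S)-1,1-dibromo-4-methyl-3-(triethylsilyloxy)hexan-2-one | CC[C@H](C)[C@H](O[Si](CC)(CC)CC)C(=O)C(Br)Br
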